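I decided to keep the books on the catalyst, counting each of its forms as a fraction of its own charge at the moment asked about.

substrate 30 mM; capture agent 30.0 mM; free catalyst 3.0 mM; impurity 0.52 mM

    substrate + free catalyst → catalyst intermediate A (k1 = 6.1 L mol⁻¹ s⁻¹)
    catalyst intermediate A → catalyst intermediate B (k2 = 4.2 s⁻¹)
    catalyst intermediate B → free catalyst + product (k3 = 0.27 s⁻¹)
    free catalyst + impurity → spent catalyst (k4 = 430 L mol⁻¹ s⁻¹)
    catalyst intermediate A + capture agent → trapped intermediate (k5 = 8.5 L mol⁻¹ s⁻¹)

- the form that holds most of the catalyst when 50 % of the substrate are converted (trapped intermediate / catalyst intermediate A / free catalyst / spent catalyst / catalyst intermediate B)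
- its share of the catalyst then

**Trap share.** Every substrate consumed passes once through catalyst intermediate A, which either goes on by step 2 at 250 min⁻¹ or is captured at 15 min⁻¹, a pseudo-first-order loss with the capture agent held at its charge. So I named the trap share, the fraction of passes that end in capture, and reckoned it as 5.72 %.

**First entries.** I booked each impurity as one catalyst lost, so spent catalyst took 17.3 % of the charge. At 50 % conversion the substrate consumed came to 5.00 catalyst charges, and the trap share of that put 28.6 % into trapped intermediate, which left 54.0 % in the working round.

**Round entries.** I let each intermediate pass on what it received, with the substrate down to 50.0 % of its charge, so that per free catalyst there stood 0.319 of catalyst intermediate B and 0.0205 of catalyst intermediate A. The books closed with free catalyst, the resting state of the round, at 40.3 %, more than trapped intermediate or any other entry.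

**The forecast.** The forecast named free catalyst at 40 %, on the ground that “most of the cycling catalyst sits as free catalyst”.

**The flask.** At 1.40 min the simulation gave free catalyst at 40.3 %, ahead of trapped intermediate at 28.2 %, with spent catalyst at 17.3 %, catalyst intermediate B at 13.4 % and catalyst intermediate A at 0.830 %, so the forecast held.

**Trap again.** Carried to 25.0 min, with 0.029 % of the substrate left, the trap share books 57.2 % of the catalyst charge, and this flask read 55.7 % of trapped intermediate. With the trap share set to zero at 50 % conversion, my ledger returned the trapped entry of that moment to the round and raised free catalyst, and with it the rate of step 1 at equal substrate, by a factor of 1.51. The simulated run without the capture step ran faster than this flask at 50 % conversion, the capture step being the reason, with a rate of 1.58 times the actual one.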